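Numbering follows the isochromene of the target (O2, C1, C3, C4, C4a, C5, C6, C7, C8, C8a; C7 is R). Retrosynthesis: cut the octanoate O–acyl bond, then the pyran O2–C3 bond (back to a formyl carbon C1 on C8a and a C3≡C4 alkyne on C4a), then the carbocycle at C6–C7 and C4a–C8a.
Enabling feature: C7 is a quaternary carbon between the C6 and C8 ketones, so ring C4a/C5/C6/C7/C8/C8a cannot aromatize and is a 2,2-disubstituted cyclohexene-1,3-dione. The C8 ketone with its two α-carbons (C8a, C7) is a 1,3-bis-nucleophile, and C6(=O)–C5=C4a is a 1,3-bis-electrophile at the carboxylic acid level.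
Forward: a formyl ketone (C1, C8a, C8, C7) and a β-bromo enynoate (C6, C5, C4a, C4, C3, heptyl) are joined in one flask by vinylic substitution (C4a–C8a) and dianion Dieckmann closure (C6–C7). The carbocycle therefore arises first, directly at the azaphilone oxidation level, with no dearomatization.
The pyran ring is then closed by 6-endo-dig attack of the formyl oxygen on the alkyne, the auxiliary is cleaved and the tertiary alcohol is octanoylated.
Stereochemistry: C7, the only stereocentre, is created in the Dieckmann closure under the influence of a menthyloxymethyl acetal on O7. The acetal also makes the C7 epimers diastereomers, which are separated after pyran closure; the quaternary centre cannot epimerize afterwards.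

Key step: step 5

Assumption: one enantiomer of the auxiliary gives the 7R epimer in step 5; the sense of induction is to be established on the first run, with the chloromethyl menthyl ether chosen accordingly, and in either case the C7 epimers are separated as diastereomers at compound 10.

Step 1
Reactants: 1 ethyl glyoxylate
Product: 2 ethyl 3,3-dibromoprop-2-enoate
Conditions: CBr4, PPh3, CH2Cl2, 0 °C
Reagents that add atoms: carbon tetrabromide, BrC(Br)(Br)Br
Why: The dibromomethylene ylide made from CBr4 and PPh3 olefinates the aldehyde (Ramirez dibromo-olefination, the first stage of the Corey–Fuchs sequence) and leaves the ester untouched.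

Step 2
Reactants: 2 ethyl 3,3-dibromoprop-2-enoate; 3 non-1-yne
Product: 4 ethyl (2Z)-3-bromododec-2-en-4-ynoate
Conditions: Pd(PPh3)4 (5 mol %), CuI (10 mol %), iPr2NH, THF, rt
Reagents that add atoms: none
Why: Mono-Sonogashira coupling of a 1,1-dibromoalkene, in which zerovalent palladium inserts faster into the C–Br bond trans to the ester so that the bromine left behind is cis to the ester (Z); this geometry is not critical because the double bond becomes configurationally labile in 8.

Step 3
Reactants: 5 acetoin (racemic 3-hydroxybutan-2-one)
Product: 6 3-[(menthyloxy)methoxy]butan-2-one (both epimers at the butanone C3)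
Conditions: iPr2NEt, n-Bu4NI (cat.), CH2Cl2, 0 °C to rt
Reagents that add atoms: menthyl chloromethyl ether (the enantiomer that leads to the 7R series), CC1CCC(C(C1)OCCl)C(C)C
Why: O-alkylation of the secondary alcohol by an α-chloro ether (acetal protection of the methoxymethyl type) installs the chiral acetal, and the carbinol centre of 5 need not be defined because it is planarized in step 5.

Step 4
Reactants: 6 3-[(menthyloxy)methoxy]butan-2-one
Product: 7 (1Z)-1-hydroxy-4-[(menthyloxy)methoxy]pent-1-en-3-one (enol form of the β-keto aldehyde)
Conditions: NaH, HCO2Et, THF, 0 °C to rt; then AcOH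
Reagents that add atoms: ethyl formate, CCOC=O
Why: Crossed Claisen condensation (formylation) of the methyl ketone, regioselective for the methyl group because only that adduct is held as a stabilized 1,3-dicarbonyl enolate, whereas formylation at the tertiary carbon would be reversible.

Step 5
Reactants: 7 (1Z)-1-hydroxy-4-[(menthyloxy)methoxy]pent-1-en-3-one; 4 ethyl (2Z)-3-bromododec-2-en-4-ynoate
Product: 9 (2R)-6-(hydroxymethylidene)-2-[(menthyloxy)methoxy]-2-methyl-5-(non-1-yn-1-yl)cyclohex-4-ene-1,3-dione, via substitution adduct 8 (not isolated)
Conditions: NaH (2.1 equiv), THF, 0 °C to rt; then LiN(iPr)2 (1.2 equiv), −78 to 0 °C; AcOH quench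
Reagents that add atoms: none
Why: Proposed new method: the sodium enolate of 7 attacks C3 of 4 through its central carbon by addition–elimination (nucleophilic vinylic substitution of a β-bromo enoate by a 1,3-dicarbonyl anion, a known reaction type), and loss of bromide gives the enolate of 8, in which the future C8a carries no hydrogen and the alkyne leaves no γ-hydrogen on the enoate, so that LiN(iPr)2 is expected to remove only the C7–H and form the 1,3-dicarbonyl dianion. This dianion acylates itself at its terminal carbon on the ethyl ester (closest known types: γ-acylation of β-dicarbonyl dianions by esters and the Michael–Claisen synthesis of cyclohexane-1,3-diones), the carbocycle closing in the 6-(enolendo)-exo-trig mode with loss of ethoxide. The C4a–C8a bond is formed first and between the two molecules, so only this one ring closes here; the product is held as a delocalized vinylogous-acid anion, which drives the acylation and guards it against retro-Claisen cleavage. The new stereocentre C7 is set in the acylation: lithium is chelated between the enolate oxygen on C8 and the acetal oxygen on C7, the menthyloxymethyl group screens one face of the planar enolate, and the ester, tied to the same chain through the cis C4a=C5 bond, is delivered to the other face. The step needs carbon- rather than oxygen-attack in the substitution (favoured by the soft acceptor and the sodium enolate in THF), carbon-acylation at C7 rather than lactonization through an enolate oxygen (favoured by the far higher nucleophilicity of the dianion terminus at low temperature) and facial selectivity at C7 (secured only by the auxiliary). What is new is the combination in one flask and the auxiliary-biased formation of an oxygenated quaternary centre by such a Dieckmann closure.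

Step 6
Reactants: 9 (2R)-6-(hydroxymethylidene)-2-[(menthyloxy)methoxy]-2-methyl-5-(non-1-yn-1-yl)cyclohex-4-ene-1,3-dione
Product: 10 (7R)-3-heptyl-7-[(menthyloxy)methoxy]-7-methyl-6H-isochromene-6,8(7H)-dione
Conditions: CuI (10 mol %), iPr2NEt, CH2Cl2, rt; then chromatography (removal of the 7S epimer)
Reagents that add atoms: none
Why: Copper-catalysed 6-endo-dig cycloisomerization, in which the hydroxymethylidene (formyl) oxygen adds to the alkyne activated by monovalent copper, is the reaction type used to close the pyran ring of azaphilones, and the two C7 epimers are diastereomeric acetals that can be separated at this stage.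

Step 7
Reactants: 10 (7R)-3-heptyl-7-[(menthyloxy)methoxy]-7-methyl-6H-isochromene-6,8(7H)-dione
Product: 11 (7R)-3-heptyl-7-hydroxy-7-methyl-6H-isochromene-6,8(7H)-dione
Conditions: CF3CO2H, CH2Cl2, H2O (trace), 0 °C to rt
Reagents that add atoms: none
Why: Acid hydrolysis of the formaldehyde acetal (cleavage of a methoxymethyl-type ether) frees the tertiary alcohol, while the vinylogous ester chromophore should tolerate acid and the quaternary C7 cannot epimerize.

Step 8
Reactants: 11 (7R)-3-heptyl-7-hydroxy-7-methyl-6H-isochromene-6,8(7H)-dione
Product: 12 (7R)-3-heptyl-7-methyl-6,8-dioxo-7,8-dihydro-6H-isochromen-7-yl octanoate (target)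
Conditions: octanoyl chloride, DMAP, Et3N, CH2Cl2, 0 °C to rt
Reagents that add atoms: octanoyl chloride, CCCCCCCC(=O)Cl
Why: DMAP-catalysed acylation of the tertiary alcohol through the acylpyridinium ion (nucleophilic acyl-transfer catalysis) is the usual way to esterify the C7 hydroxyl of azaphilones and does not touch the stereocentre.

Compound list (menthyl = 5-methyl-2-(propan-2-yl)cyclohexyl, from one enantiomer of menthol; menthyl stereochemistry not shown in the SMILES)
1 | ethyl glyoxylate (ethyl 2-oxoacetate) | O=CC(=O)OCC | starting material
2 | ethyl 3,3-dibromoprop-2-enoate | CCOC(=O)C=C(Br)Br | intermediate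
3 | non-1-yne | C#CCCCCCCC | starting material
4 | ethyl (2Z)-3-bromododec-2-en-4-ynoate | CCCCCCCC#C/C(Br)=C/C(=O)OCC | intermediate
5 | acetoin (racemic 3-hydroxybutan-2-one) | CC(O)C(C)=O | starting material
6 | 3-[(menthyloxy)methoxy]butan-2-one, both epimers at the butanone C3 | CC1CCC(C(C1)OCOC(C)C(C)=O)C(C)C | intermediate
7 | (1Z)-1-hydroxy-4-[(menthyloxy)methoxy]pent-1-en-3-one, enol of the β-keto aldehyde, both epimers at C4 | CC1CCC(C(C1)OCOC(C)C(=O)/C=C\O)C(C)C | intermediate
8 | ethyl (2Z)-3-{1-(hydroxymethylidene)-3-[(menthyloxy)methoxy]-2-oxobutyl}dodec-2-en-4-ynoate, formed in the flask in step 5 | CC1CCC(C(C1)OCOC(C)C(=O)C(=CO)/C(C#CCCCCCCC)=C\C(=O)OCC)C(C)C | intermediate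
9 | (2R)-6-(hydroxymethylidene)-2-[(menthyloxy)methoxy]-2-methyl-5-(non-1-yn-1-yl)cyclohex-4-ene-1,3-dione (vinylogous acid; the ring C2 is C7 of the target) | CC1CCC(C(C1)OCO[C@]2(C)C(=O)C=C(C#CCCCCCCC)C(=CO)C2=O)C(C)C | intermediate
10 | (7R)-3-heptyl-7-[(menthyloxy)methoxy]-7-methyl-6H-isochromene-6,8(7H)-dione | CC1CCC(C(C1)OCO[C@]2(C)C(=O)C=C3C=C(CCCCCCC)OC=C3C2=O)C(C)C | intermediate
11 | (7R)-3-heptyl-7-hydroxy-7-methyl-6H-isochromene-6,8(7H)-dione | O[C@]1(C)C(=O)C=C2C=C(CCCCCCC)OC=C2C1=O | intermediate
12 | (7R)-3-heptyl-7-methyl-6,8-dioxo-7,8-dihydro-6H-isochromen-7-yl octanoate | CCCCCCCC(=O)O[C@]1(C)C(=O)C=C2C=C(CCCCCCC)OC=C2C1=O | target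

Total step count: 8.
Longest linear sequence: 6 steps (steps 3, 4, 5, 6, 7, 8 from acetoin 5; equally steps 1, 2, 5, 6, 7, 8 from 1).

Steps most likely to fail

1. Step 5 (proposed new method). What may go wrong: oxygen- instead of carbon-vinylation of the enolate, premature lactonization onto the ester before the dianion is formed, competing propargylic deprotonation by the amide base, or poor facial selectivity in the ring closure. Fallback by known chemistry, setting out from non-1-yne 3 and coming back at 11: Sonogashira coupling of 3 (PdCl2(PPh3)2, CuI, Et3N, DMF) with 6-bromo-2,4-dihydroxy-3-methylbenzaldehyde F1, itself made by Vilsmeier formylation (POCl3, DMF) of 5-bromo-2-methylbenzene-1,3-diol, gives 2,4-dihydroxy-3-methyl-6-(non-1-yn-1-yl)benzaldehyde F2. Copper-mediated enantioselective oxidative dearomatization of F2 with [Cu(MeCN)4]PF6, (–)-sparteine and O2 (iPr2NEt, DMAP, CH2Cl2, −78 to −10 °C), the ligand antipode expected to serve the 7R series of C5-unsubstituted azaphilones, hydroxylates the methyl-bearing ring carbon and should give (2R)-2-hydroxy-6-(hydroxymethylidene)-2-methyl-5-(non-1-yn-1-yl)cyclohex-4-ene-1,3-dione F3. Cycloisomerization of F3 under the conditions of step 6 closes the pyran ring and gives 11 directly, so that step 7 is not needed and step 8 completes the synthesis.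

2. Step 6. What may go wrong: ring closure through the wrong oxygen (the C6 carbonyl or enol oxygen adding to the alkyne in a 5-exo-dig mode) or copper-induced decomposition of the vinylogous acid. Fallback setting out from 9 and coming back at 10, in which the pyran is closed through a 1,5-dicarbonyl compound and not through the alkyne: hydration of the alkyne (Hg(OTf)2, divalent mercury, catalytic; H2O, MeCN), with oxygen entering at C3, the alkyne carbon remote from the electron-poor ring, gives (2R)-6-(hydroxymethylidene)-2-[(menthyloxy)methoxy]-2-methyl-5-(2-oxononyl)cyclohex-4-ene-1,3-dione F4. Mild acid (PPTS, toluene, 50 °C) then condenses the enol oxygen of this ketone with the hydroxymethylidene carbon, with loss of water, to give 10.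

3. Step 2. What may go wrong: double coupling to the enediyne and erosion of site selectivity in the oxidative addition. Fallback setting out from 2 (used with 7 and 3) and coming back at 9, in which the alkyne is introduced after the annulation: dibromoacrylate 2 is taken through the conditions of step 5 with 7 (carrying the menthyl enantiomer that delivers the R configuration at the new quaternary centre). Vinylic substitution of one bromine and dianion Dieckmann closure should give (2R)-5-bromo-6-(hydroxymethylidene)-2-[(menthyloxy)methoxy]-2-methylcyclohex-4-ene-1,3-dione F5, a vinylogous acyl bromide whose geometry is fixed by the ring. Sonogashira coupling of F5 with 3 (PdCl2(PPh3)2, CuI, Et3N, THF, rt) then gives 9.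

Further compounds
F1 | step 5 | 6-bromo-2,4-dihydroxy-3-methylbenzaldehyde | O=Cc1c(Br)cc(O)c(C)c1O
F2 | step 5 | 2,4-dihydroxy-3-methyl-6-(non-1-yn-1-yl)benzaldehyde | O=Cc1c(C#CCCCCCCC)cc(O)c(C)c1O
F3 | step 5 | (2R)-2-hydroxy-6-(hydroxymethylidene)-2-methyl-5-(non-1-yn-1-yl)cyclohex-4-ene-1,3-dione | O[C@]1(C)C(=O)C=C(C#CCCCCCCC)C(=CO)C1=O
F4 | step 6 | (2R)-6-(hydroxymethylidene)-2-[(menthyloxy)methoxy]-2-methyl-5-(2-oxononyl)cyclohex-4-ene-1,3-dione | CC1CCC(C(C1)OCO[C@]2(C)C(=O)C=C(CC(=O)CCCCCCC)C(=CO)C2=O)C(C)C
F5 | step 2 | (2R)-5-bromo-6-(hydroxymethylidene)-2-[(menthyloxy)methoxy]-2-methylcyclohex-4-ene-1,3-dione | CC1CCC(C(C1)OCO[C@]2(C)C(=O)C=C(Br)C(=CO)C2=O)C(C)C
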